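I read the flask at 2.5 min, so what I needed was the clock of E over that span.

E 0.10 M; Q 0.200 M; L 0.10 mM; time 2.5 min

    G + L ⇌ G.L (K1 = 23 M⁻¹, k1 = 43000 M⁻¹ s⁻¹)
    E + G.L ⇌ E.G.L (K2 = 77 M⁻¹, k2 = 390 M⁻¹ s⁻¹)
    E.G.L ⇌ D (K3 = 0.69, k3 = 370 s⁻¹)
    D → L + X (k4 = 770 s⁻¹)
    Q ⇌ G, rate k5*(cs5 - [G]) while solid is left; crystals form when [G] > cs5 (cs5 = 11 mM, k5 = 0.48 s⁻¹)

- the X standing at 2.5 min, as a percentage of the E charged
- the change that raises the amount of X at 2.5 min, in percent of the E charged most ("none" if none brings more than 2 percentage points) (blue / violet / red / none)
- amount of X at 2.5 min, in percent of the E charged, after red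

- blue: doubling the dissolution coefficient of step 5, all else as stated
- violet: doubling the amount of L, all else as stated
- red: doubling the solubility in step 5, all else as stated

- solid, in amounts per volume of the solution: Q
- at the start none of Q is in solution
- run time (flask): 2.5 min

My reckoning, rung by rung from the fastest:

- G.L lost its G with a half-life of 0.371 ms, while E took up G.L with a much longer half-life of 17.8 ms, so I kept L and G.L in balance with G; taking these two as the forms that hold the catalyst, I put G.L at full solubility at 20.2% of the catalyst charged, and L, holding more of it, as the resting state.
- E.G.L went on through D at 218 s⁻¹ and fell back at 5.06 s⁻¹, and G.L captured E at 39.0 s⁻¹; since capture was slower than the way on through D, I took capture as the rate-limiting step.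
- Dissolution had a half-life of 1.44 s, much shorter than the run, so I let G follow its solubility, short by the rate over 0.48 s⁻¹; I replaced that falling shortfall by half its starting value, which put G at a mean 92.5% of solubility, and I counted on Q, charged above E, to last the run.
- I then let E decay as a pseudo-first-order species, with the mean clock, the capture constant times the mean share of G.L times the charge of L, equal to 0.00740 s⁻¹, which gave 67.0%; to test the use of a mean, I held G at its starting shortfall and at full solubility instead, which gave 64.5% and 69.3%.
- For red, G.L at full solubility rose to 33.6%, G stood at a mean 93.8% of the new solubility, and the clock became 0.0126 s⁻¹, giving 84.8%; comparing the clocks, I chose violet.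

The forecast, reasoning that “L is dilute, so I treat the catalyst forms as steady”, gave 64% (from 62% to 66%), 83% after red (from 81% to 85%), and violet as the best change, so its first two figures lay below mine.

The flask gave 64.2%, 82.8% after red, and violet as the best change, with gains of 23 percentage points for violet, 19 points for red and 1.5 points for blue.

- Read from the flask, the clock was 0.00685 s⁻¹, below my 0.00740 s⁻¹. The neighbouring flask was charged with 2.5 × 10⁻⁵ M of L, a quarter of the first flask's charge, all else held. Scaling my clock by that charge and holding the mean share of G.L gave 0.00185 s⁻¹, and so 24.2% of X at 2.50 min. The neighbouring flask stood at 23.2% of X, with 76.8% of its E left.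

The numbers stand for no real mixture; the run is a simulation.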